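**Strategy**

Everything rests on cutting the side chain at C14'–C15' and C16'–C17', so that C15', C16' and the hydroxymethyl carbon come from 3,3-diethoxyprop-1-yne. The key step exploits the trisubstituted C15'=C16' olefin, in which C14' and C17' are cis and the CH2OH carbon on C16' is trans to C14': syn carbocupration of the alkyne by the organocopper of the chromene half, then retentive alkylation with homogeranyl iodide, should form both C–C bonds and fix this geometry in one flask. The precursor is the silyl-protected (S)-2H-chromene (benzene ring A, pyran ring B, C2 stereocentre from a Sharpless epoxide) whose C1'–C14' chain ends in a primary iodide.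

Key step: step 15

Remark: side-chain carbons are numbered C1' to C24' outward from ring carbon C2; L-(+)-diethyl tartrate is taken to give the (2S,3S)-epoxide of this E-allylic alcohol, and its C3–O bond, never broken afterwards, becomes the C2–O1 bond of the (S)-chromene.

**Fragment 1 (chromene head iodide)**

Step 1
Reactants: 1 (2E,6E,10E)-geranylgeraniol
Product: 2 (2S,3S)-2,3-epoxygeranylgeraniol
Conditions: Ti(OiPr)4 (cat.), L-(+)-diethyl tartrate (cat.), t-BuOOH, 4 Å MS, CH2Cl2, −20 °C
Reagents that add atoms: tert-butyl hydroperoxide, CC(C)(C)OO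
Why: Katsuki–Sharpless asymmetric epoxidation is hydroxyl-directed, so only the 2,3-olefin of the tetraene should react, and the L-(+)-tartrate ligand controls the face of oxygen delivery to give the (2S,3S)-epoxide, which sets the future C2 stereocentre of the chromene.

Step 2
Reactants: 2 (2S,3S)-2,3-epoxygeranylgeraniol
Product: 3 (2R,3S)-2-(chloromethyl)-3-methyl-3-[(3E,7E)-4,8,12-trimethyltrideca-3,7,11-trienyl]oxirane
Conditions: PPh3, CCl4, NaHCO3, reflux
Reagents that add atoms: carbon tetrachloride, ClC(Cl)(Cl)Cl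
Why: Appel chlorination converts the primary alcohol into the chloride under buffered, non-acidic conditions that should leave the trisubstituted epoxide closed and both stereocentres untouched, the C2 descriptor changing only because CH2Cl now outranks the ring carbon.

Step 3
Reactants: 3 (2R,3S)-epoxy chloride
Product: 4 (3S,6E,10E)-3,7,11,15-tetramethylhexadeca-6,10,14-trien-1-yn-3-ol
Conditions: LiN(iPr)2 (3.5 equiv), THF, −78 to −30 °C; then H2O
Reagents that add atoms: none
Why: Base-induced double elimination of a 2,3-epoxy chloride (deprotonation next to chlorine opens the epoxide at C2–O to a chlorovinyl alkoxide, which loses HCl to the alkyne) never breaks the C3–O bond, so the tertiary propargylic alcohol should keep the (S) configuration of the epoxide.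

Step 4
Reactants: 5 4-bromo-3-iodophenol
Product: 6 (4-bromo-3-iodophenoxy)triisopropylsilane
Conditions: TIPSCl, imidazole, DMF, rt
Reagents that add atoms: triisopropylsilyl chloride, CC(C)[Si](Cl)(C(C)C)C(C)C
Why: Silylation of the phenol gives a bulky aryl silyl ether that should withstand carbonate base at 100 °C, organolithium reagents at low temperature and mild aqueous acid, and that fluoride removes at the end.

Step 5
Reactants: 4 (S)-alkynol; 6 (4-bromo-3-iodophenoxy)triisopropylsilane
Product: 7 (3S,6E,10E)-1-[2-bromo-5-(triisopropylsilyloxy)phenyl]-3,7,11,15-tetramethylhexadeca-6,10,14-trien-1-yn-3-ol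
Conditions: Pd(PPh3)2Cl2 (cat.), CuI (cat.), Et3N, THF, rt
Reagents that add atoms: none
Why: In this Sonogashira coupling zerovalent palladium inserts into the C–I bond far faster than into the C–Br bond, so the alkyne should be attached only at the iodinated carbon while the bromide is kept for ring closure and the carbinol centre is not involved.

Step 6
Reactants: 7 aryl alkynol
Product: 8 (1Z,3S,6E,10E)-1-[2-bromo-5-(triisopropylsilyloxy)phenyl]-3,7,11,15-tetramethylhexadeca-1,6,10,14-tetraen-3-ol
Conditions: H2 (1 atm), Pd/CaCO3–Pb(OAc)2 (Lindlar catalyst), quinoline, EtOAc, rt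
Reagents that add atoms: none
Why: Lindlar semihydrogenation delivers both hydrogens syn from the poisoned palladium surface and should stop at the Z-styrenyl olefin, leaving the aryl bromide and the trisubstituted olefins untouched.

Step 7
Reactants: 8 (Z)-alkenol
Product: 9 triisopropyl{[(2S)-2-methyl-2-[(3E,7E)-4,8,12-trimethyltrideca-3,7,11-trienyl]-2H-chromen-6-yl]oxy}silane
Conditions: CuI (cat.), 3,4,7,8-tetramethyl-1,10-phenanthroline, Cs2CO3, toluene, 100 °C
Reagents that add atoms: none
Why: In this intramolecular Ullmann-type C–O coupling the Z-olefin holds the tertiary alkoxide beside the C–Br bond, so copper-mediated aryl–oxygen bond formation should close the six-membered pyran ring B, and the stereocentre keeps its configuration because its own C–O bond is not broken.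

Step 8
Reactants: 9 silyl-protected chromene
Product: 10 (2E,6E,10E)-2,6,10-trimethyl-13-[(2S)-2-methyl-6-(triisopropylsilyloxy)-2H-chromen-2-yl]trideca-2,6,10-trien-1-ol
Conditions: SeO2 (cat.), salicylic acid (cat.), t-BuOOH, CH2Cl2, 0 °C to rt, stopped at partial conversion
Reagents that add atoms: selenium dioxide, O=[Se]=O; tert-butyl hydroperoxide, CC(C)(C)OO
Why: Riley-type allylic oxidation (ene reaction, then [2,3]-sigmatropic shift of the allylseleninic acid) should attack the most electron-rich and least hindered terminal isopropylidene group and hydroxylate its E-methyl, the usual site selectivity for polyprenyl chains.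

Step 9
Reactants: 10 terminal allylic alcohol
Product: 11 (2S)-2-[(3E,7E,11E)-13-bromo-4,8,12-trimethyltrideca-3,7,11-trienyl]-2-methyl-6-(triisopropylsilyloxy)-2H-chromene
Conditions: CBr4, PPh3, CH2Cl2, 0 °C
Reagents that add atoms: carbon tetrabromide, BrC(Br)(Br)Br
Why: Appel bromination replaces the primary allylic hydroxyl by SN2 displacement of the oxyphosphonium group under neutral conditions, which should preserve the E olefin, the chromene and the aryl silyl ether.

Step 10
Reactants: 11 allylic bromide
Product: 12 (2S)-2-methyl-2-[(3E,7E,11E)-4,8,12-trimethyl-14-(phenylthio)tetradeca-3,7,11-trienyl]-6-(triisopropylsilyloxy)-2H-chromene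
Conditions: PhSMe, n-BuLi, DABCO, THF, 0 °C; then 11, −78 to 0 °C
Reagents that add atoms: thioanisole (as its lithio derivative), CSc1ccccc1
Why: SN2 alkylation of (phenylthio)methyllithium by the primary allylic bromide is a known one-carbon homologation of polyprenyl bromides and should add C14' without touching the olefin geometry.

Step 11
Reactants: 12 homoallylic phenyl sulfide
Product: 14 fragment 1 iodide (2S)-2-[(3E,7E,11E)-14-iodo-4,8,12-trimethyltetradeca-3,7,11-trienyl]-2-methyl-6-(triisopropylsilyloxy)-2H-chromene, via S-methylsulfonium iodide 13 (not isolated)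
Conditions: MeI (excess), NaI, DMF, 75 °C, sealed vessel
Reagents that add atoms: methyl iodide, CI; sodium iodide, [Na+].[I-]
Why: S-methylation gives the sulfonium salt 13, from which iodide displaces thioanisole at the primary carbon by SN2 (sulfide-to-iodide exchange), neutral conditions that the chromene and the silyl ether should tolerate.

**Fragment 2 (homogeranyl iodide)**

Step 12
Reactants: 15 geraniol
Product: 16 geranyl bromide
Conditions: PBr3, Et2O, −10 °C
Reagents that add atoms: phosphorus tribromide, BrP(Br)Br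
Why: Displacement of the allylic hydroxyl through its phosphite ester with PBr3 at low temperature is the standard, geometry-retaining route to geranyl bromide.

Step 13
Reactants: 16 geranyl bromide
Product: 17 [(3E)-4,8-dimethylnona-3,7-dienyl](phenyl)sulfane
Conditions: PhSMe, n-BuLi, DABCO, THF, 0 °C; then 16, −78 to 0 °C
Reagents that add atoms: thioanisole (as its lithio derivative), CSc1ccccc1
Why: SN2 alkylation of (phenylthio)methyllithium by the allylic bromide should give the one-carbon homologue with the E olefin intact.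

Step 14
Reactants: 17 homogeranyl phenyl sulfide
Product: 19 fragment 2 iodide (3E)-1-iodo-4,8-dimethylnona-3,7-diene, via S-methylsulfonium iodide 18 (not isolated)
Conditions: MeI (excess), NaI, DMF, 75 °C, sealed vessel
Reagents that add atoms: methyl iodide, CI; sodium iodide, [Na+].[I-]
Why: The same sulfide-to-iodide exchange (S-methylation, then SN2 attack of iodide at the primary carbon of sulfonium salt 18) should release the homoallylic iodide and thioanisole.

**Coupling and end game**

Step 15
Reactants: 14 fragment 1 iodide; 20 3,3-diethoxyprop-1-yne; 19 fragment 2 iodide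
Product: 24 silyl-protected C16' diethyl acetal (2S)-2-[(3E,7E,11E,15E,19E)-16-(diethoxymethyl)-4,8,12,20,24-pentamethylpentacosa-3,7,11,15,19,23-hexaenyl]-2-methyl-6-(triisopropylsilyloxy)-2H-chromene, via alkyllithium 21 (not isolated), via alkylcopper 22 (not isolated), via alkenylcopper 23 (not isolated)
Conditions: t-BuLi (2.1 equiv), Et2O, −78 °C; CuBr·SMe2 (1.0 equiv), Et2O/SMe2, −45 °C; 20 (1.0 equiv), −45 to −25 °C; then 19 (2 equiv), P(OEt)3, HMPA (or DMPU), −30 °C to rt
Reagents that add atoms: none
Why: Iodine–lithium exchange on 14 and transmetalation with CuBr·SMe2 give the alkylcopper 22, which adds across the triple bond of 20 through a four-centre syn transition state, the alkyl group going to the terminal carbon (new C14'–C15' bond) and copper to the carbon next to the acetal, where the ethoxy oxygens coordinate the metal. The alkenylcopper 23 holds its geometry at low temperature and is alkylated by the primary iodide 19 with retention (oxidative addition to a transient trivalent copper species, then reductive elimination, helped by P(OEt)3 and the polar cosolvent), which forms the C16'–C17' bond. The closest known reaction type is the Normant carbocupration of acetylenic acetals followed by alkylation of the resulting alkenylcopper, a classical entry to α-substituted enal acetals. No ring closes and no stereocentre is formed, and the (S) centre at C2 is remote and untouched. The step needs regioselectivity and olefin geometry: acetal coordination secures the first, and syn addition plus retentive alkylation place C14' and C17' cis with the acetal carbon trans to C14'. Loss of ethoxide from 23 by β-elimination is held back by keeping the lithium-based reagent in Et2O below −25 °C until the electrophile is present.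

Step 16
Reactants: 24 silyl-protected C16' diethyl acetal
Product: 25 silyl-protected (15'E)-enal (2E)-2-[(3E)-4,8-dimethylnona-3,7-dienyl]-substituted 2-enal carrying CHO on C16'
Conditions: PPTS (cat.), acetone/H2O, rt
Reagents that add atoms: water, O
Why: Acid-catalysed acetal hydrolysis of an α,β-unsaturated diethyl acetal proceeds through an easily formed conjugated oxocarbenium ion, so mild acid should suffice, and the enal geometry (CHO trans to C14') is also the thermodynamically preferred one.

Step 17
Reactants: 25 silyl-protected enal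
Product: 26 silyl-protected allylic alcohol [(2S)-chromene 6-O-TIPS ether with CH2OH on C16']
Conditions: NaBH4, CeCl3·7H2O, MeOH/THF, 0 °C
Reagents that add atoms: none
Why: Luche reduction with CeCl3-activated NaBH4 in methanol should reduce the enal carbonyl in the 1,2 sense only, giving the allylic alcohol without touching any olefin.

Step 18
Reactants: 26 silyl-protected allylic alcohol
Product: 27 target (2S)-2-[(3E,7E,11E,15E,19E)-16-(hydroxymethyl)-4,8,12,20,24-pentamethylpentacosa-3,7,11,15,19,23-hexaenyl]-2-methyl-2H-chromen-6-ol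
Conditions: Bu4NF, AcOH, THF, 0 °C, argon
Reagents that add atoms: none
Why: Fluoride-mediated desilylation, driven by the strong Si–F bond, should free the phenol, and the acetic acid buffer keeps the electron-rich chromenol from standing as its air-sensitive phenoxide.

**Compound list**

1 | (2E,6E,10E)-geranylgeraniol | CC(C)=CCC/C(C)=C/CC/C(C)=C/CC/C(C)=C/CO | starting material
2 | (2S,3S)-2,3-epoxygeranylgeraniol, [(2S,3S)-3-methyl-3-[(3E,7E)-4,8,12-trimethyltrideca-3,7,11-trienyl]oxiran-2-yl]methanol | CC(C)=CCC/C(C)=C/CC/C(C)=C/CC[C@]1(C)O[C@H]1CO | intermediate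
3 | (2R,3S)-2-(chloromethyl)-3-methyl-3-[(3E,7E)-4,8,12-trimethyltrideca-3,7,11-trienyl]oxirane | CC(C)=CCC/C(C)=C/CC/C(C)=C/CC[C@]1(C)O[C@H]1CCl | intermediate
4 | (3S,6E,10E)-3,7,11,15-tetramethylhexadeca-6,10,14-trien-1-yn-3-ol | CC(C)=CCC/C(C)=C/CC/C(C)=C/CC[C@](C)(O)C#C | intermediate
5 | 4-bromo-3-iodophenol | Oc1ccc(Br)c(I)c1 | starting material
6 | (4-bromo-3-iodophenoxy)triisopropylsilane | CC(C)[Si](Oc1ccc(Br)c(I)c1)(C(C)C)C(C)C | intermediate
7 | (3S,6E,10E)-1-[2-bromo-5-(triisopropylsilyloxy)phenyl]-3,7,11,15-tetramethylhexadeca-6,10,14-trien-1-yn-3-ol | CC(C)=CCC/C(C)=C/CC/C(C)=C/CC[C@](C)(O)C#Cc1cc(O[Si](C(C)C)(C(C)C)C(C)C)ccc1Br | intermediate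
8 | (1Z,3S,6E,10E)-1-[2-bromo-5-(triisopropylsilyloxy)phenyl]-3,7,11,15-tetramethylhexadeca-1,6,10,14-tetraen-3-ol | CC(C)=CCC/C(C)=C/CC/C(C)=C/CC[C@](C)(O)/C=C\c1cc(O[Si](C(C)C)(C(C)C)C(C)C)ccc1Br | intermediate
9 | triisopropyl{[(2S)-2-methyl-2-[(3E,7E)-4,8,12-trimethyltrideca-3,7,11-trienyl]-2H-chromen-6-yl]oxy}silane | CC(C)=CCC/C(C)=C/CC/C(C)=C/CC[C@@]1(C)C=Cc2cc(O[Si](C(C)C)(C(C)C)C(C)C)ccc2O1 | intermediate
10 | (2E,6E,10E)-2,6,10-trimethyl-13-[(2S)-2-methyl-6-(triisopropylsilyloxy)-2H-chromen-2-yl]trideca-2,6,10-trien-1-ol | OC/C(C)=C/CC/C(C)=C/CC/C(C)=C/CC[C@@]1(C)C=Cc2cc(O[Si](C(C)C)(C(C)C)C(C)C)ccc2O1 | intermediate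
11 | (2S)-2-[(3E,7E,11E)-13-bromo-4,8,12-trimethyltrideca-3,7,11-trienyl]-2-methyl-6-(triisopropylsilyloxy)-2H-chromene | BrC/C(C)=C/CC/C(C)=C/CC/C(C)=C/CC[C@@]1(C)C=Cc2cc(O[Si](C(C)C)(C(C)C)C(C)C)ccc2O1 | intermediate
12 | (2S)-2-methyl-2-[(3E,7E,11E)-4,8,12-trimethyl-14-(phenylthio)tetradeca-3,7,11-trienyl]-6-(triisopropylsilyloxy)-2H-chromene | S(CC/C(C)=C/CC/C(C)=C/CC/C(C)=C/CC[C@@]1(C)C=Cc2cc(O[Si](C(C)C)(C(C)C)C(C)C)ccc2O1)c3ccccc3 | intermediate
13 | S-methylsulfonium iodide of 12 (methyl and phenyl on sulfur and the C14' chain, mixture at sulfur) | C[S+](CC/C(C)=C/CC/C(C)=C/CC/C(C)=C/CC[C@@]1(C)C=Cc2cc(O[Si](C(C)C)(C(C)C)C(C)C)ccc2O1)c3ccccc3.[I-] | intermediate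
14 | fragment 1, (2S)-2-[(3E,7E,11E)-14-iodo-4,8,12-trimethyltetradeca-3,7,11-trienyl]-2-methyl-6-(triisopropylsilyloxy)-2H-chromene | ICC/C(C)=C/CC/C(C)=C/CC/C(C)=C/CC[C@@]1(C)C=Cc2cc(O[Si](C(C)C)(C(C)C)C(C)C)ccc2O1 | intermediate
15 | geraniol | CC(C)=CCC/C(C)=C/CO | starting material
16 | geranyl bromide, (2E)-1-bromo-3,7-dimethylocta-2,6-diene | CC(C)=CCC/C(C)=C/CBr | intermediate
17 | [(3E)-4,8-dimethylnona-3,7-dienyl](phenyl)sulfane | CC(C)=CCC/C(C)=C/CCSc1ccccc1 | intermediate
18 | [(3E)-4,8-dimethylnona-3,7-dienyl](methyl)(phenyl)sulfonium iodide | CC(C)=CCC/C(C)=C/CC[S+](C)c1ccccc1.[I-] | intermediate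
19 | fragment 2, (3E)-1-iodo-4,8-dimethylnona-3,7-diene | CC(C)=CCC/C(C)=C/CCI | intermediate
20 | 3,3-diethoxyprop-1-yne | C#CC(OCC)OCC | starting material
21 | alkyllithium of fragment 1 (lithium on C14') | [Li]CC/C(C)=C/CC/C(C)=C/CC/C(C)=C/CC[C@@]1(C)C=Cc2cc(O[Si](C(C)C)(C(C)C)C(C)C)ccc2O1 | intermediate
22 | alkylcopper of fragment 1 (copper on C14') | [Cu]CC/C(C)=C/CC/C(C)=C/CC/C(C)=C/CC[C@@]1(C)C=Cc2cc(O[Si](C(C)C)(C(C)C)C(C)C)ccc2O1 | intermediate
23 | alkenylcopper (copper on C16' cis to C14', diethoxymethyl group trans to C14') | CCOC(OCC)/C([Cu])=C/CC/C(C)=C/CC/C(C)=C/CC/C(C)=C/CC[C@@]1(C)C=Cc2cc(O[Si](C(C)C)(C(C)C)C(C)C)ccc2O1 | intermediate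
24 | (2S)-2-[(3E,7E,11E,15E,19E)-16-(diethoxymethyl)-4,8,12,20,24-pentamethylpentacosa-3,7,11,15,19,23-hexaenyl]-2-methyl-6-(triisopropylsilyloxy)-2H-chromene | CC(C)=CCC/C(C)=C/CC/C(=C\CC/C(C)=C/CC/C(C)=C/CC/C(C)=C/CC[C@@]1(C)C=Cc2cc(O[Si](C(C)C)(C(C)C)C(C)C)ccc2O1)C(OCC)OCC | intermediate
25 | silyl-protected (15'E)-enal: as 24 with CHO in place of CH(OEt)2 on C16' | CC(C)=CCC/C(C)=C/CC/C(=C\CC/C(C)=C/CC/C(C)=C/CC/C(C)=C/CC[C@@]1(C)C=Cc2cc(O[Si](C(C)C)(C(C)C)C(C)C)ccc2O1)C=O | intermediate
26 | silyl-protected allylic alcohol: as 24 with CH2OH on C16' | CC(C)=CCC/C(C)=C/CC/C(=C\CC/C(C)=C/CC/C(C)=C/CC/C(C)=C/CC[C@@]1(C)C=Cc2cc(O[Si](C(C)C)(C(C)C)C(C)C)ccc2O1)CO | intermediate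
27 | (2S)-2-[(3E,7E,11E,15E,19E)-16-(hydroxymethyl)-4,8,12,20,24-pentamethylpentacosa-3,7,11,15,19,23-hexaenyl]-2-methyl-2H-chromen-6-ol | CC(C)=CCC/C(C)=C/CC/C(=C\CC/C(C)=C/CC/C(C)=C/CC/C(C)=C/CC[C@@]1(C)C=Cc2cc(O)ccc2O1)CO | target

**Step count**

Total: 18 steps. Longest linear sequence: 14 steps from geranylgeraniol (steps 1, 2, 3, 5, 6, 7, 8, 9, 10, 11, 15, 16, 17, 18).

**Steps most likely to fail, with fallbacks**

Step 15. Several processes could go wrong here:
- the lithium-derived alkylcopper may add to the alkyne too slowly;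
- the reagent may deprotonate the terminal alkyne instead of adding to it;
- the alkenylcopper may lose ethoxide by β-elimination before it is alkylated;
- the alkylation may lag, so that the alkenylcopper is merely protonated on work-up.

The fallback gives up the alkyne linchpin and builds the C15'=C16' olefin by olefination. It sets out from 14 and 19 and rejoins the route at 26, passing over 24 and 25. The alkyllithium 21, made from 14 as before, is formylated with DMF (Bouveault aldehyde synthesis) to the C15' aldehyde F1. Triethyl phosphonoacetate is alkylated with 19 (NaH, DMF) to the α-homogeranyl phosphonate F2. Horner–Wadsworth–Emmons olefination of F1 with the sodium salt of F2 in THF should give mainly the E-enoate F3, with the ester trans to C14'; the minor geometric isomer would be removed by chromatography. Reduction with iBu2AlH in CH2Cl2 at −78 °C then gives 26.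

Step 8. The allylic oxidation may also attack the internal trisubstituted olefins, or run on to the enal. The fallback sets out from 9 and returns at 10, replacing direct C–H oxidation by degradation and rebuilding of the chain terminus:
- NBS in aqueous THF at 0 °C, which is known to favour the terminal olefin of polyprenyl chains, to the bromohydrin F4;
- K2CO3 in MeOH to the terminal epoxide F5;
- H5IO6 in THF/Et2O to cleave F5 to the C11' aldehyde F6 and acetone;
- the stabilised ylide Ph3P=C(CH3)CO2Et in CH2Cl2 to the E-enoate F7;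
- iBu2AlH in CH2Cl2 at −78 °C to the allylic alcohol 10.

Step 10. The basic carbanion may attack the far end of the allyl system (allylic transposition) or cause elimination, and the allylic bromide may decompose on handling. The later sulfonium cleavage of step 11 may also stall. The fallback sets out from 10 and returns at 14, passing over 11, 12 and 13; it replaces the sulfur-based homologation by olefination and hydroboration:
- MnO2 in CH2Cl2 to the E-enal F8;
- Wittig methylenation with Ph3P=CH2 (from Ph3PCH3Br and KOtBu, THF) to the terminal diene F9;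
- 9-BBN in THF, which should hydroborate only the monosubstituted vinyl group, then NaBO3·4H2O to the homoallylic alcohol F10;
- I2, PPh3 and imidazole in CH2Cl2 to the iodide 14.

**Further compounds**

F1 | step 15 | (4E,8E,12E)-4,8,12-trimethyl-15-[(2S)-2-methyl-6-(triisopropylsilyloxy)-2H-chromen-2-yl]pentadeca-4,8,12-trienal | O=CCC/C(C)=C/CC/C(C)=C/CC/C(C)=C/CC[C@@]1(C)C=Cc2cc(O[Si](C(C)C)(C(C)C)C(C)C)ccc2O1
F2 | step 15 | ethyl (5E)-2-(diethoxyphosphoryl)-6,10-dimethylundeca-5,9-dienoate (racemic at C2) | CC(C)=CCC/C(C)=C/CCC(C(=O)OCC)P(=O)(OCC)OCC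
F3 | step 15 | ethyl ester corresponding to 25 (CO2Et on C16', trans to C14', silyl ether kept) | CC(C)=CCC/C(C)=C/CC/C(=C\CC/C(C)=C/CC/C(C)=C/CC/C(C)=C/CC[C@@]1(C)C=Cc2cc(O[Si](C(C)C)(C(C)C)C(C)C)ccc2O1)C(=O)OCC
F4 | step 8 | terminal bromohydrin of 9 (Br on C11', OH on C12', both epimers at C11') | CC(C)(O)C(Br)CC/C(C)=C/CC/C(C)=C/CC[C@@]1(C)C=Cc2cc(O[Si](C(C)C)(C(C)C)C(C)C)ccc2O1
F5 | step 8 | terminal 11',12'-epoxide of 9 (both epimers at C11') | CC1(C)OC1CC/C(C)=C/CC/C(C)=C/CC[C@@]2(C)C=Cc3cc(O[Si](C(C)C)(C(C)C)C(C)C)ccc3O2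
F6 | step 8 | (4E,8E)-4,8-dimethyl-11-[(2S)-2-methyl-6-(triisopropylsilyloxy)-2H-chromen-2-yl]undeca-4,8-dienal | O=CCC/C(C)=C/CC/C(C)=C/CC[C@@]1(C)C=Cc2cc(O[Si](C(C)C)(C(C)C)C(C)C)ccc2O1
F7 | step 8 | ethyl (2E,6E,10E)-2,6,10-trimethyl-13-[(2S)-2-methyl-6-(triisopropylsilyloxy)-2H-chromen-2-yl]trideca-2,6,10-trienoate | CCOC(=O)/C(C)=C/CC/C(C)=C/CC/C(C)=C/CC[C@@]1(C)C=Cc2cc(O[Si](C(C)C)(C(C)C)C(C)C)ccc2O1
F8 | step 10 | (2E,6E,10E)-2,6,10-trimethyl-13-[(2S)-2-methyl-6-(triisopropylsilyloxy)-2H-chromen-2-yl]trideca-2,6,10-trienal | O=C/C(C)=C/CC/C(C)=C/CC/C(C)=C/CC[C@@]1(C)C=Cc2cc(O[Si](C(C)C)(C(C)C)C(C)C)ccc2O1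
F9 | step 10 | (2S)-2-methyl-2-[(3E,7E,11E)-4,8,12-trimethyltetradeca-3,7,11,13-tetraenyl]-6-(triisopropylsilyloxy)-2H-chromene | C=C/C(C)=C/CC/C(C)=C/CC/C(C)=C/CC[C@@]1(C)C=Cc2cc(O[Si](C(C)C)(C(C)C)C(C)C)ccc2O1
F10 | step 10 | (3E,7E,11E)-3,7,11-trimethyl-14-[(2S)-2-methyl-6-(triisopropylsilyloxy)-2H-chromen-2-yl]tetradeca-3,7,11-trien-1-ol | OCC/C(C)=C/CC/C(C)=C/CC/C(C)=C/CC[C@@]1(C)C=Cc2cc(O[Si](C(C)C)(C(C)C)C(C)C)ccc2O1
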